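**Retrosynthetic overview**
1. The quinone is unveiled last: target 14 ⇐ hydroquinone 13 (mild oxidation) ⇐ tribenzyl ether 12 (hydrogenolysis).
2. The pyranone ring (the only ring built) is closed through its O1–C2 bond by a catalytic enantioselective intramolecular oxa-Michael addition of alkylidene β-keto ester 10, followed by loss of the tert-butyl ester.
3. The key C–C bond (C2–C3) comes from an intermolecular Knoevenagel-type aldol condensation of A-ring β-keto ester 5 with B-ring aldehyde 9.
4. 5 ⇐ acetophenone 4 (Claisen-type C-acylation) ⇐ 2',4',6'-trihydroxyacetophenone 1 (C-methylation, 4-O-methylation, mono-benzylation).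
5. 9 ⇐ methoxyhydroquinone 6 (bis-benzylation, Vilsmeier formylation). Both benzene rings are bought.

Assumption: the quinidine-derived thiourea is taken to give the (2S) series; if the first cyclisation proves to be (2R), the quinine-derived pseudoenantiomer is used with nothing else changed.

**Route**

Step 1
Reactants: 1 1-(2,4,6-trihydroxyphenyl)ethan-1-one
Product: 2 1-(2,4,6-trihydroxy-3,5-dimethylphenyl)ethan-1-one
Conditions: NaOMe (3 equiv), MeI (2.4 equiv), MeOH, 0 °C → reflux; then aq. HCl; crystallisation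
Reagents that add atoms: iodomethane CI
Why: Base-mediated C-methylation of the enolate-like phloroglucinol phenoxide takes place at the two free ring carbons, and limiting MeI to about two equivalents holds back dearomatising over-alkylation.

Step 2
Reactants: 2 1-(2,4,6-trihydroxy-3,5-dimethylphenyl)ethan-1-one
Product: 3 1-(2,6-dihydroxy-4-methoxy-3,5-dimethylphenyl)ethan-1-one
Conditions: Me2SO4 (1.0 equiv), K2CO3 (1.1 equiv), acetone, rt
Reagents that add atoms: dimethyl sulfate COS(=O)(=O)OC
Why: Williamson O-methylation is selective for the 4-OH because it is the most acidic hydroxyl and the only one not tied up in a hydrogen bond to the acetyl carbonyl.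

Step 3
Reactants: 3 1-(2,6-dihydroxy-4-methoxy-3,5-dimethylphenyl)ethan-1-one
Product: 4 1-[2-(benzyloxy)-6-hydroxy-4-methoxy-3,5-dimethylphenyl]ethan-1-one
Conditions: BnBr (1.05 equiv), K2CO3 (1.2 equiv), DMF, rt
Reagents that add atoms: benzyl bromide BrCc1ccccc1
Why: Williamson etherification stops after one benzylation because the remaining ortho-hydroxyl is strongly chelated to the ketone and much less nucleophilic.

Step 4
Reactants: 4 1-[2-(benzyloxy)-6-hydroxy-4-methoxy-3,5-dimethylphenyl]ethan-1-one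
Product: 5 tert-butyl 3-[2-(benzyloxy)-6-hydroxy-4-methoxy-3,5-dimethylphenyl]-3-oxopropanoate
Conditions: LiHMDS (3.3 equiv), THF, −78 °C; Boc2O (1.1 equiv), −78 → 0 °C; 1 M HCl quench
Reagents that add atoms: di-tert-butyl dicarbonate CC(C)(C)OC(=O)OC(=O)OC(C)(C)C
Why: Crossed Claisen-type C-acylation of the lithium enolate of the methyl ketone by Boc2O gives the β-keto ester, which the excess base deprotonates at once so that it is not acylated twice, and the bulky tert-butyl ester does not lactonise onto the phenoxide.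

Step 5
Reactants: 6 2-methoxybenzene-1,4-diol
Product: 7 1,4-bis(benzyloxy)-2-methoxybenzene
Conditions: BnBr (2.3 equiv), K2CO3 (3 equiv), DMF, 60 °C, N2
Reagents that add atoms: benzyl bromide BrCc1ccccc1
Why: Double Williamson benzylation masks the air-sensitive hydroquinone as a bis-ether that is removable later by neutral hydrogenolysis.

Step 6
Reactants: 7 1,4-bis(benzyloxy)-2-methoxybenzene
Product: 9 2,5-bis(benzyloxy)-4-methoxybenzaldehyde, via aryl iminium chloride 8 (not isolated)
Conditions: POCl3 (1.5 equiv), DMF, 0 → 70 °C; then ice-water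
Reagents that add atoms: N,N-dimethylformamide CN(C)C=O; water O
Why: Vilsmeier–Haack formylation attacks the position para to OMe and ortho to OBn, the most activated unhindered site, just as 1,2,4-trimethoxybenzene gives 2,4,5-trimethoxybenzaldehyde.

Step 7
Reactants: 5 tert-butyl 3-[2-(benzyloxy)-6-hydroxy-4-methoxy-3,5-dimethylphenyl]-3-oxopropanoate; 9 2,5-bis(benzyloxy)-4-methoxybenzaldehyde
Product: 10 tert-butyl 2-[2-(benzyloxy)-6-hydroxy-4-methoxy-3,5-dimethylbenzoyl]-3-[2,5-bis(benzyloxy)-4-methoxyphenyl]prop-2-enoate (E/Z mixture)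
Conditions: piperidine (10 mol%), AcOH (10 mol%), 4 Å MS, toluene, rt; rapid silica plug
Reagents that add atoms: none
Why: Knoevenagel (aldol-type) condensation of the active methylene with the aryl aldehyde under piperidinium acetate forms the future C2–C3 bond and joins the two halves, the alkene geometry being irrelevant because the double bond is consumed in the next step.

Step 8
Reactants: 10 tert-butyl 2-[2-(benzyloxy)-6-hydroxy-4-methoxy-3,5-dimethylbenzoyl]-3-[2,5-bis(benzyloxy)-4-methoxyphenyl]prop-2-enoate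
Product: 12 (2S)-5-(benzyloxy)-2-[2,5-bis(benzyloxy)-4-methoxyphenyl]-7-methoxy-6,8-dimethylchroman-4-one, via tert-butyl (2S)-flavanone-3-carboxylate 11 (not isolated)
Conditions: 1-[3,5-bis(trifluoromethyl)phenyl]-3-(9-deoxy-epi-quinidin-9-yl)thiourea (10 mol%), toluene, −25 °C; then TsOH·H2O (0.5 equiv), 80 °C; recrystallise to ≥99% ee
Reagents that add atoms: none
Why: In this bifunctional thiourea-catalysed intramolecular oxa-Michael addition the thiourea binds the β-keto ester and the quinuclidine delivers the phenol to one face of the alkylidene, setting C2 as S, after which TsOH cleaves the tert-butyl ester and the β-keto acid decarboxylates without touching C2.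

Step 9
Reactants: 12 (2S)-5-(benzyloxy)-2-[2,5-bis(benzyloxy)-4-methoxyphenyl]-7-methoxy-6,8-dimethylchroman-4-one
Product: 13 (2S)-2-(2,5-dihydroxy-4-methoxyphenyl)-5-hydroxy-7-methoxy-6,8-dimethylchroman-4-one
Conditions: H2 (1 atm), 10% Pd/C, EtOAc/MeOH, rt; filter through Celite under N2, use at once
Reagents that add atoms: none
Why: Pd-catalysed hydrogenolysis removes the three O-benzyl groups under neutral conditions that neither open the pyranone ring nor epimerise C2.

Step 10
Reactants: 13 (2S)-2-(2,5-dihydroxy-4-methoxyphenyl)-5-hydroxy-7-methoxy-6,8-dimethylchroman-4-one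
Product: 14 2-[(2S)-5-hydroxy-7-methoxy-6,8-dimethyl-4-oxochroman-2-yl]-5-methoxycyclohexa-2,5-diene-1,4-dione
Conditions: Ag2O (2 equiv), Na2SO4, EtOAc, rt, dark
Reagents that add atoms: none
Why: Ag2O dehydrogenates the electron-rich para-hydroquinone to the quinone under neutral conditions, while the chelated 5-OH (which has no ortho or para oxygen partner) and the C2 stereocentre are left alone.

**Compound list**
1 | 1-(2,4,6-trihydroxyphenyl)ethan-1-one | CC(=O)c1c(O)cc(O)cc1O | starting material
2 | 1-(2,4,6-trihydroxy-3,5-dimethylphenyl)ethan-1-one | CC(=O)c1c(O)c(C)c(O)c(C)c1O | intermediate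
3 | 1-(2,6-dihydroxy-4-methoxy-3,5-dimethylphenyl)ethan-1-one | CC(=O)c1c(O)c(C)c(OC)c(C)c1O | intermediate
4 | 1-[2-(benzyloxy)-6-hydroxy-4-methoxy-3,5-dimethylphenyl]ethan-1-one | CC(=O)c1c(OCc2ccccc2)c(C)c(OC)c(C)c1O | intermediate
5 | tert-butyl 3-[2-(benzyloxy)-6-hydroxy-4-methoxy-3,5-dimethylphenyl]-3-oxopropanoate | CC(C)(C)OC(=O)CC(=O)c1c(OCc2ccccc2)c(C)c(OC)c(C)c1O | intermediate
6 | 2-methoxybenzene-1,4-diol (methoxyhydroquinone) | COc1cc(O)ccc1O | starting material
7 | 1,4-bis(benzyloxy)-2-methoxybenzene | COc1cc(OCc2ccccc2)ccc1OCc1ccccc1 | intermediate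
8 | N-[2,5-bis(benzyloxy)-4-methoxybenzylidene]-N-methylmethanaminium chloride (not isolated) | C[N+](C)=Cc1cc(OCc2ccccc2)c(OC)cc1OCc1ccccc1.[Cl-] | intermediate
9 | 2,5-bis(benzyloxy)-4-methoxybenzaldehyde | COc1cc(OCc2ccccc2)c(C=O)cc1OCc1ccccc1 | intermediate
10 | tert-butyl 2-[2-(benzyloxy)-6-hydroxy-4-methoxy-3,5-dimethylbenzoyl]-3-[2,5-bis(benzyloxy)-4-methoxyphenyl]prop-2-enoate (E/Z mixture) | CC(C)(C)OC(=O)C(=Cc1cc(OCc2ccccc2)c(OC)cc1OCc1ccccc1)C(=O)c1c(OCc2ccccc2)c(C)c(OC)c(C)c1O | intermediate
11 | tert-butyl (2S)-5-(benzyloxy)-2-[2,5-bis(benzyloxy)-4-methoxyphenyl]-7-methoxy-6,8-dimethyl-4-oxochromane-3-carboxylate (C3 epimers/enol, not isolated) | CC(C)(C)OC(=O)C1C(=O)c2c(OCc3ccccc3)c(C)c(OC)c(C)c2O[C@@H]1c1cc(OCc2ccccc2)c(OC)cc1OCc1ccccc1 | intermediate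
12 | (2S)-5-(benzyloxy)-2-[2,5-bis(benzyloxy)-4-methoxyphenyl]-7-methoxy-6,8-dimethylchroman-4-one | O=C1C[C@@H](c2cc(OCc3ccccc3)c(OC)cc2OCc2ccccc2)Oc2c(C)c(OC)c(C)c(OCc3ccccc3)c12 | intermediate
13 | (2S)-2-(2,5-dihydroxy-4-methoxyphenyl)-5-hydroxy-7-methoxy-6,8-dimethylchroman-4-one | O=C1C[C@@H](c2cc(O)c(OC)cc2O)Oc2c(C)c(OC)c(C)c(O)c12 | intermediate
14 | 2-[(2S)-5-hydroxy-7-methoxy-6,8-dimethyl-4-oxochroman-2-yl]-5-methoxycyclohexa-2,5-diene-1,4-dione | COC1=CC(=O)C([C@@H]2CC(=O)c3c(O)c(C)c(OC)c(C)c3O2)=CC1=O | target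

**Totals**
Total step count: 10. Longest linear sequence: 8 steps (steps 1, 2, 3, 4, 7, 8, 9, 10); the B-ring branch is 2 steps (steps 5, 6).

**Steps most likely to fail, with fallbacks**

Step 4: the dianion may be acylated on oxygen (phenoxide or enolate) instead of carbon. The fallback sets out from 4 and acylates oxygen on purpose (Boc2O, cat. DMAP, MeCN, rt) to give 2-acetyl-3-(benzyloxy)-5-methoxy-4,6-dimethylphenyl tert-butyl carbonate F1. LDA (2.2 equiv, THF, −78 → 0 °C) then moves the Boc group from oxygen to the enolate carbon in a Baker–Venkataraman-type anionic acyl migration, phenoxide being the better leaving group. This comes back to the route at 5.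

Step 7: the electron-rich, ortho-substituted aldehyde may condense slowly, and the free phenol may close the ring prematurely to racemic material under amine catalysis. The fallback sets out from 5 and silylates the phenol (TBSCl, imidazole, DMF) to give tert-butyl 3-[2-(benzyloxy)-6-(tert-butyldimethylsilyloxy)-4-methoxy-3,5-dimethylphenyl]-3-oxopropanoate F2. With the phenol masked, the condensation with 9 can be forced (piperidine/AcOH, benzene, Dean–Stark) to the O-silyl alkylidene tert-butyl 2-[2-(benzyloxy)-6-(tert-butyldimethylsilyloxy)-4-methoxy-3,5-dimethylbenzoyl]-3-[2,5-bis(benzyloxy)-4-methoxyphenyl]prop-2-enoate F3. HF·pyridine (THF, 0 °C) then frees the phenol under non-basic conditions, and the route is rejoined at 10.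

Step 8: the enantioselectivity on this hindered, very electron-rich substrate may be insufficient, or the acidic decarboxylation may erode it. The fallback sets out from 4 together with 9. A Claisen–Schmidt aldol condensation (KOH, EtOH, rt) gives the chalcone (E)-1-[2-(benzyloxy)-6-hydroxy-4-methoxy-3,5-dimethylphenyl]-3-[2,5-bis(benzyloxy)-4-methoxyphenyl]prop-2-en-1-one F4. NaOAc in refluxing EtOH closes it to the racemic flavanone rac-5-(benzyloxy)-2-[2,5-bis(benzyloxy)-4-methoxyphenyl]-7-methoxy-6,8-dimethylchroman-4-one F5. Preparative chiral SFC on an amylose-type phase then delivers the (2S)-enantiomer, which is 12, where the route is rejoined. The unwanted antipode is racemised with NaOAc/EtOH and recycled.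

**Further compounds**
F1 | step 4 | 2-acetyl-3-(benzyloxy)-5-methoxy-4,6-dimethylphenyl tert-butyl carbonate | CC(=O)c1c(OCc2ccccc2)c(C)c(OC)c(C)c1OC(=O)OC(C)(C)C
F2 | step 7 | tert-butyl 3-[2-(benzyloxy)-6-(tert-butyldimethylsilyloxy)-4-methoxy-3,5-dimethylphenyl]-3-oxopropanoate | CC(C)(C)OC(=O)CC(=O)c1c(OCc2ccccc2)c(C)c(OC)c(C)c1O[Si](C)(C)C(C)(C)C
F3 | step 7 | tert-butyl 2-[2-(benzyloxy)-6-(tert-butyldimethylsilyloxy)-4-methoxy-3,5-dimethylbenzoyl]-3-[2,5-bis(benzyloxy)-4-methoxyphenyl]prop-2-enoate | CC(C)(C)OC(=O)C(=Cc1cc(OCc2ccccc2)c(OC)cc1OCc1ccccc1)C(=O)c1c(OCc2ccccc2)c(C)c(OC)c(C)c1O[Si](C)(C)C(C)(C)C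
F4 | step 8 | (E)-1-[2-(benzyloxy)-6-hydroxy-4-methoxy-3,5-dimethylphenyl]-3-[2,5-bis(benzyloxy)-4-methoxyphenyl]prop-2-en-1-one | O=C(/C=C/c1cc(OCc2ccccc2)c(OC)cc1OCc1ccccc1)c1c(OCc2ccccc2)c(C)c(OC)c(C)c1O
F5 | step 8 | rac-5-(benzyloxy)-2-[2,5-bis(benzyloxy)-4-methoxyphenyl]-7-methoxy-6,8-dimethylchroman-4-one | O=C1CC(c2cc(OCc3ccccc3)c(OC)cc2OCc2ccccc2)Oc2c(C)c(OC)c(C)c(OCc3ccccc3)c12
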